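**Convention and assumption:** the target is made exactly as drawn, i.e. 5S,8R,9R,13R in halimane numbering (C4 gem-dimethyl carbon, C5 ring-fusion CH, C8 CHMe, C9 quaternary carbon, C1=C10 alkene, C11–C16 side chain) with a 2S glycerol unit. Commercial (R)-(+)-pulegone and (R)-solketal supply the absolute configuration.

## Retrosynthetic overview

1. Target ⇒ diterpenoid acid 21 + (R)-solketal 22 (Steglich ester, acetonide removal, primary-selective acetylation).
2. Acid 21 ⇒ (E)-allylic alcohol 18 (C13 by Ru–BINAP hydrogenation) ⇒ alkyne 15 (Negishi carboalumination) ⇒ bicyclic ester 12.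
3. Ring A is formed last: C1=C10 by intramolecular McMurry coupling of keto aldehyde 11.
4. C9–C11: Michael addition of the ring B ketone enolate 9 to tert-butyl acrylate 8 sets the quaternary centre.
5. Ring B (preformed), C8 and the C4 carbon come from (R)-pulegone 1 by cuprate addition of a three-carbon acetal Grignard, methylation and equilibration.

## Route

**Step 1**
Reactants: 1 (R)-(+)-pulegone; 2 2-(2-bromoethyl)-1,3-dioxolane
Product: 4 (5R)-2-[4-(1,3-dioxolan-2-yl)-2-methylbutan-2-yl]-5-methylcyclohexan-1-one as a C2-epimer mixture, via Grignard reagent 3 (not isolated)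
Conditions: 2, Mg, THF, 25–30 °C; then 1, CuBr·SMe2 (20 mol %), THF–Me2S, −40 → 0 °C; aq NH4Cl
Reagents that add atoms: none
Why: Copper-catalysed conjugate addition of the Grignard reagent to the β,β-disubstituted enone of pulegone (as in the 8-phenylmenthone preparation) builds the quaternary C4 and the C4–C5 bond, with C8 (R) carried over from pulegone and C5 formed as an epimer mixture that is corrected in step 3.

**Step 2**
Reactants: 4 the conjugate-addition ketone (epimer mixture)
Product: 6 (3R)-6-[4-(1,3-dioxolan-2-yl)-2-methylbutan-2-yl]-2,3-dimethylcyclohexan-1-one as a mixture of C2 and C6 epimers, via lithium enolate 5 (not isolated)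
Conditions: LDA (commercial solution, 1.1 equiv), THF, −78 °C; MeI, −78 → −20 °C
Reagents that add atoms: iodomethane, CI
Why: Kinetic enolate alkylation in which LDA deprotonates the unhindered C9 methylene and not the neopentyl C5 methine, so the methyl group (C20) goes regioselectively to C9, whose configuration is still free to equilibrate.

**Step 3**
Reactants: 6 the methylated ketone mixture
Product: 7 (2S,3R,6S)-6-[4-(1,3-dioxolan-2-yl)-2-methylbutan-2-yl]-2,3-dimethylcyclohexan-1-one
Conditions: NaOMe (0.3 equiv), MeOH, 40 °C, 16 h; chromatography, minor isomers re-equilibrated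
Reagents that add atoms: none
Why: Base-mediated epimerisation under thermodynamic control funnels both α-centres into the chair with all three substituents equatorial (estimated about 3:1 over the other isomers), which fixes the C5 tert-alkyl group trans to the C8 methyl (5S) and the C9 methyl trans to the C8 methyl.

**Step 4**
Reactants: 7 the all-equatorial ketone; 8 tert-butyl prop-2-enoate (tert-butyl acrylate)
Product: 10 tert-butyl 3-[(1R,3S,6R)-3-[4-(1,3-dioxolan-2-yl)-2-methylbutan-2-yl]-1,6-dimethyl-2-oxocyclohexyl]propanoate, via lithium enolate 9 (not isolated)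
Conditions: LDA (commercial solution, 1.1 equiv), THF, −78 → −20 °C; then 8, −78 °C; AcOH quench at −78 °C
Reagents that add atoms: none
Why: Intermolecular Michael addition of the tetrasubstituted lithium enolate (C9–H is removed in preference to the shielded neopentyl C5–H) to the acrylate joins ring B to the side-chain fragment at C9–C11, and because the ring is locked by the equatorial tert-alkyl and methyl groups the acceptor enters along the axial trajectory on the face of the axial H5 (chair-like transition state), which places C11 axial and leaves the methyl equatorial, that is 9R.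

**Step 5**
Reactants: 10 the Michael adduct
Product: 11 tert-butyl 3-[(1R,3S,6R)-1,6-dimethyl-3-(2-methyl-5-oxopentan-2-yl)-2-oxocyclohexyl]propanoate
Conditions: PPTS (cat.), acetone–H2O (10:1), 55 °C
Reagents that add atoms: water, O
Why: Acid-catalysed acetal hydrolysis frees the aldehyde under conditions too mild to cleave the tert-butyl ester or to enolise the hindered ketone towards C5.

**Step 6**
Reactants: 11 the keto aldehyde
Product: 12 tert-butyl 3-[(1R,2R,4aS)-1,2,5,5-tetramethyl-1,2,3,4,4a,5,6,7-octahydronaphthalen-1-yl]propanoate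
Conditions: TiCl3(DME)1.5, Zn–Cu couple, DME, reflux; 11 added over 24 h by syringe pump (high dilution)
Reagents that add atoms: none
Why: Intramolecular McMurry carbonyl coupling (low-valent titanium) of the keto aldehyde closes ring A and places the alkene regiospecifically between the two former carbonyl carbons (C1=C10), after which C5 can no longer epimerise.

**Step 7**
Reactants: 12 the bicyclic tert-butyl ester
Product: 13 3-[(1R,2R,4aS)-1,2,5,5-tetramethyl-1,2,3,4,4a,5,6,7-octahydronaphthalen-1-yl]propan-1-ol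
Conditions: LiAlH4, THF, 0 °C → rt; Fieser work-up
Reagents that add atoms: none
Why: Hydride reduction of the ester to the primary alcohol touches no stereocentre and leaves the trisubstituted alkene alone.

**Step 8**
Reactants: 13 the propanol
Product: 14 3-[(1R,2R,4aS)-1,2,5,5-tetramethyl-1,2,3,4,4a,5,6,7-octahydronaphthalen-1-yl]propanal
Conditions: TEMPO (10 mol %), PhI(OAc)2 (1.1 equiv), CH2Cl2, rt
Reagents that add atoms: none
Why: The TEMPO/PhI(OAc)2 (oxoammonium) oxidation stops cleanly at the aldehyde and does not affect the ring alkene.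

**Step 9**
Reactants: 14 the propanal
Product: 15 (1R,2R,4aS)-1-(but-3-yn-1-yl)-1,2,5,5-tetramethyl-1,2,3,4,4a,5,6,7-octahydronaphthalene
Conditions: dimethyl (1-diazo-2-oxopropyl)phosphonate, K2CO3, MeOH, 0 °C → rt
Reagents that add atoms: dimethyl (1-diazo-2-oxopropyl)phosphonate, CC(=O)C(=[N+]=[N-])P(=O)(OC)OC
Why: The Ohira–Bestmann variant of the Seyferth–Gilbert homologation converts the aldehyde into the terminal alkyne with one added carbon (C14) under mildly basic conditions.

**Step 10**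
Reactants: 15 the terminal alkyne
Product: 18 (2E)-3-methyl-5-[(1R,2R,4aS)-1,2,5,5-tetramethyl-1,2,3,4,4a,5,6,7-octahydronaphthalen-1-yl]pent-2-en-1-ol, via alkenylalane 16 (not isolated), via lithium aluminate 17 (not isolated)
Conditions: Me3Al (3 equiv), Cp2ZrCl2 (25 mol %), CH2Cl2, 0 °C → rt; then n-BuLi, THF, −78 °C; (CH2O)n, → rt
Reagents that add atoms: trimethylaluminium, C[Al](C)C; paraformaldehyde (as formaldehyde), C=O
Why: Negishi zirconium-catalysed carboalumination adds methyl and aluminium syn across the alkyne with the methyl (C16) on the internal carbon, and hydroxymethylation of the derived aluminate with retention gives the (E)-trisubstituted allylic alcohol (>98% E).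

**Step 11**
Reactants: 18 the (E)-allylic alcohol
Product: 19 (3R)-3-methyl-5-[(1R,2R,4aS)-1,2,5,5-tetramethyl-1,2,3,4,4a,5,6,7-octahydronaphthalen-1-yl]pentan-1-ol
Conditions: H2 (30 atm), Ru(OAc)2[(S)-BINAP] (1 mol %), MeOH, rt
Reagents that add atoms: none
Why: Noyori hydroxyl-directed asymmetric hydrogenation, in the same sense as geraniol to (R)-citronellol with the (S)-BINAP catalyst, reduces only the allylic alcohol double bond and sets C13 as R while the isolated trisubstituted ring alkene is untouched.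

**Step 12**
Reactants: 19 the saturated alcohol
Product: 21 (3R)-3-methyl-5-[(1R,2R,4aS)-1,2,5,5-tetramethyl-1,2,3,4,4a,5,6,7-octahydronaphthalen-1-yl]pentanoic acid, via aldehyde 20 (not isolated)
Conditions: TEMPO (20 mol %), PhI(OAc)2 (2.5 equiv), MeCN–H2O (1:1), rt
Reagents that add atoms: water, O
Why: TEMPO/PhI(OAc)2 oxidation in aqueous acetonitrile takes the primary alcohol through the aldehyde hydrate to the acid without touching the alkene or C13, which is β to the carbonyl and cannot epimerise.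

**Step 13**
Reactants: 21 the acid; 22 (R)-solketal, [(4R)-2,2-dimethyl-1,3-dioxolan-4-yl]methanol
Product: 23 [(4S)-2,2-dimethyl-1,3-dioxolan-4-yl]methyl (3R)-3-methyl-5-[(1R,2R,4aS)-1,2,5,5-tetramethyl-1,2,3,4,4a,5,6,7-octahydronaphthalen-1-yl]pentanoate
Conditions: DCC (1.2 equiv), DMAP (10 mol %), CH2Cl2, 0 °C → rt
Reagents that add atoms: none
Why: Steglich esterification acylates the primary hydroxyl of (R)-solketal, whose untouched stereocentre becomes glycerol C2 of the target (the descriptor changes from R to S only because the priorities change).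

**Step 14**
Reactants: 23 the solketal ester
Product: 24 (2S)-2,3-dihydroxypropyl (3R)-3-methyl-5-[(1R,2R,4aS)-1,2,5,5-tetramethyl-1,2,3,4,4a,5,6,7-octahydronaphthalen-1-yl]pentanoate
Conditions: Amberlyst-15 (H+ form), MeOH–H2O (95:5), rt; used at once
Reagents that add atoms: none
Why: Mild acid-catalysed acetonide hydrolysis on a sulfonic acid resin at room temperature frees the 1,2-diol with minimal acyl migration and without isomerising the alkene.

**Step 15**
Reactants: 24 the monoacylglycerol diol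
Product: 25 (2S)-3-(acetyloxy)-2-hydroxypropyl (3R)-3-methyl-5-[(1R,2R,4aS)-1,2,5,5-tetramethyl-1,2,3,4,4a,5,6,7-octahydronaphthalen-1-yl]pentanoate (target, CNP0317518.1)
Conditions: AcCl (1.05 equiv), 2,4,6-collidine (2 equiv), CH2Cl2, −78 °C
Reagents that add atoms: acetyl chloride, CC(Cl)=O
Why: Chemoselective acylation with acetyl chloride and the hindered base collidine at low temperature acetylates the primary hydroxyl far faster than the secondary one, giving the 1,3-diacylglycerol with the 2S centre unchanged.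

## Compound list

1 | (R)-(+)-pulegone, (5R)-5-methyl-2-(propan-2-ylidene)cyclohexan-1-one | CC(C)=C1CC[C@@H](C)CC1=O | starting material
2 | 2-(2-bromoethyl)-1,3-dioxolane | BrCCC1OCCO1 | starting material
3 | [2-(1,3-dioxolan-2-yl)ethyl]magnesium bromide (not isolated) | Br[Mg]CCC1OCCO1 | intermediate
4 | (5R)-2-[4-(1,3-dioxolan-2-yl)-2-methylbutan-2-yl]-5-methylcyclohexan-1-one (C2-epimer mixture) | C[C@@H]1CCC(C(C)(C)CCC2OCCO2)C(=O)C1 | intermediate
5 | lithium (3R)-6-[4-(1,3-dioxolan-2-yl)-2-methylbutan-2-yl]-3-methylcyclohex-1-en-1-olate (not isolated) | [Li]OC1=C[C@H](C)CCC1C(C)(C)CCC2OCCO2 | intermediate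
6 | (3R)-6-[4-(1,3-dioxolan-2-yl)-2-methylbutan-2-yl]-2,3-dimethylcyclohexan-1-one (mixture of C2 and C6 epimers) | C[C@@H]1CCC(C(C)(C)CCC2OCCO2)C(=O)C1C | intermediate
7 | (2S,3R,6S)-6-[4-(1,3-dioxolan-2-yl)-2-methylbutan-2-yl]-2,3-dimethylcyclohexan-1-one | C[C@@H]1C(=O)[C@H](C(C)(C)CCC2OCCO2)CC[C@H]1C | intermediate
8 | tert-butyl prop-2-enoate (tert-butyl acrylate) | C=CC(=O)OC(C)(C)C | starting material
9 | lithium (3R,6S)-6-[4-(1,3-dioxolan-2-yl)-2-methylbutan-2-yl]-2,3-dimethylcyclohex-1-en-1-olate (not isolated) | [Li]OC1=C(C)[C@H](C)CC[C@H]1C(C)(C)CCC2OCCO2 | intermediate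
10 | tert-butyl 3-[(1R,3S,6R)-3-[4-(1,3-dioxolan-2-yl)-2-methylbutan-2-yl]-1,6-dimethyl-2-oxocyclohexyl]propanoate | CC(C)(C)OC(=O)CC[C@@]1(C)C(=O)[C@H](C(C)(C)CCC2OCCO2)CC[C@H]1C | intermediate
11 | tert-butyl 3-[(1R,3S,6R)-1,6-dimethyl-3-(2-methyl-5-oxopentan-2-yl)-2-oxocyclohexyl]propanoate | CC(C)(C)OC(=O)CC[C@@]1(C)C(=O)[C@H](C(C)(C)CCC=O)CC[C@H]1C | intermediate
12 | tert-butyl 3-[(1R,2R,4aS)-1,2,5,5-tetramethyl-1,2,3,4,4a,5,6,7-octahydronaphthalen-1-yl]propanoate | CC(C)(C)OC(=O)CC[C@@]1(C)C2=CCCC(C)(C)[C@@H]2CC[C@H]1C | intermediate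
13 | 3-[(1R,2R,4aS)-1,2,5,5-tetramethyl-1,2,3,4,4a,5,6,7-octahydronaphthalen-1-yl]propan-1-ol | OCCC[C@@]1(C)C2=CCCC(C)(C)[C@@H]2CC[C@H]1C | intermediate
14 | 3-[(1R,2R,4aS)-1,2,5,5-tetramethyl-1,2,3,4,4a,5,6,7-octahydronaphthalen-1-yl]propanal | O=CCC[C@@]1(C)C2=CCCC(C)(C)[C@@H]2CC[C@H]1C | intermediate
15 | (1R,2R,4aS)-1-(but-3-yn-1-yl)-1,2,5,5-tetramethyl-1,2,3,4,4a,5,6,7-octahydronaphthalene | C#CCC[C@@]1(C)C2=CCCC(C)(C)[C@@H]2CC[C@H]1C | intermediate
16 | dimethyl[(1E)-2-methyl-4-[(1R,2R,4aS)-1,2,5,5-tetramethyl-1,2,3,4,4a,5,6,7-octahydronaphthalen-1-yl]but-1-en-1-yl]alumane (not isolated) | C[Al](C)/C=C(\C)CC[C@@]1(C)C2=CCCC(C)(C)[C@@H]2CC[C@H]1C | intermediate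
17 | lithium butyl(dimethyl)[(1E)-2-methyl-4-[(1R,2R,4aS)-1,2,5,5-tetramethyl-1,2,3,4,4a,5,6,7-octahydronaphthalen-1-yl]but-1-en-1-yl]aluminate (not isolated) | [Li+].CCCC[Al-](C)(C)/C=C(\C)CC[C@@]1(C)C2=CCCC(C)(C)[C@@H]2CC[C@H]1C | intermediate
18 | (2E)-3-methyl-5-[(1R,2R,4aS)-1,2,5,5-tetramethyl-1,2,3,4,4a,5,6,7-octahydronaphthalen-1-yl]pent-2-en-1-ol | OC/C=C(\C)CC[C@@]1(C)C2=CCCC(C)(C)[C@@H]2CC[C@H]1C | intermediate
19 | (3R)-3-methyl-5-[(1R,2R,4aS)-1,2,5,5-tetramethyl-1,2,3,4,4a,5,6,7-octahydronaphthalen-1-yl]pentan-1-ol | OCC[C@H](C)CC[C@@]1(C)C2=CCCC(C)(C)[C@@H]2CC[C@H]1C | intermediate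
20 | (3R)-3-methyl-5-[(1R,2R,4aS)-1,2,5,5-tetramethyl-1,2,3,4,4a,5,6,7-octahydronaphthalen-1-yl]pentanal (not isolated) | O=CC[C@H](C)CC[C@@]1(C)C2=CCCC(C)(C)[C@@H]2CC[C@H]1C | intermediate
21 | (3R)-3-methyl-5-[(1R,2R,4aS)-1,2,5,5-tetramethyl-1,2,3,4,4a,5,6,7-octahydronaphthalen-1-yl]pentanoic acid | OC(=O)C[C@H](C)CC[C@@]1(C)C2=CCCC(C)(C)[C@@H]2CC[C@H]1C | intermediate
22 | (R)-solketal, [(4R)-2,2-dimethyl-1,3-dioxolan-4-yl]methanol | OC[C@@H]1COC(C)(C)O1 | starting material
23 | [(4S)-2,2-dimethyl-1,3-dioxolan-4-yl]methyl (3R)-3-methyl-5-[(1R,2R,4aS)-1,2,5,5-tetramethyl-1,2,3,4,4a,5,6,7-octahydronaphthalen-1-yl]pentanoate | CC1(C)OC[C@@H](COC(=O)C[C@H](C)CC[C@@]2(C)C3=CCCC(C)(C)[C@@H]3CC[C@H]2C)O1 | intermediate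
24 | (2S)-2,3-dihydroxypropyl (3R)-3-methyl-5-[(1R,2R,4aS)-1,2,5,5-tetramethyl-1,2,3,4,4a,5,6,7-octahydronaphthalen-1-yl]pentanoate | OC[C@H](O)COC(=O)C[C@H](C)CC[C@@]1(C)C2=CCCC(C)(C)[C@@H]2CC[C@H]1C | intermediate
25 | (2S)-3-(acetyloxy)-2-hydroxypropyl (3R)-3-methyl-5-[(1R,2R,4aS)-1,2,5,5-tetramethyl-1,2,3,4,4a,5,6,7-octahydronaphthalen-1-yl]pentanoate | CC(=O)OC[C@H](O)COC(=O)C[C@H](C)CC[C@@]1(C)C2=CCCC(C)(C)[C@@H]2CC[C@H]1C | target

## Step count and risks

Total steps: 15. Longest linear sequence: 15 steps (1 → 25); compounds 2, 8 and 22 are used as purchased.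

The three steps most likely to fail:

**Step 1** (conjugate addition of a thermally fragile acetal Grignard to a β,β-disubstituted enone; enolisation or 1,2-addition may compete). The fallback sets out from 1 and uses the robust 3-butenylmagnesium bromide with CuBr·SMe2 to give (5R)-5-methyl-2-(2-methylhex-5-en-2-yl)cyclohexan-1-one F1. Ozonolysis (O3, CH2Cl2–MeOH, −78 °C, then PPh3) gives 4-methyl-4-[(4R)-4-methyl-2-oxocyclohexyl]pentanal F2. Aldehyde-selective acetalisation (ethylene glycol, PPTS, benzene, reflux), which the hindered ketone does not undergo, comes back to the route at 4.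

**Step 4** (the hindered tetrasubstituted enolate may add sluggishly to the acrylate, or oligomerise it; the face selectivity rests on a conformational argument, not on a direct precedent). The fallback sets out from 7 and alkylates the same enolate 9 irreversibly with allyl bromide (THF, −78 → 0 °C), which enters on the same axial face, to give (2R,3R,6S)-6-[4-(1,3-dioxolan-2-yl)-2-methylbutan-2-yl]-2,3-dimethyl-2-(prop-2-en-1-yl)cyclohexan-1-one F3. PPTS in wet acetone gives 4-[(1S,3R,4R)-3,4-dimethyl-2-oxo-3-(prop-2-en-1-yl)cyclohexyl]-4-methylpentanal F4, and McMurry coupling gives (1R,2R,4aS)-1,2,5,5-tetramethyl-1-(prop-2-en-1-yl)-1,2,3,4,4a,5,6,7-octahydronaphthalene F5. Hydroboration of the terminal alkene only (9-BBN, THF, then NaOH/H2O2) comes back to the route at 13.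

**Step 6** (McMurry coupling onto a ketone flanked by a quaternary and a neopentyl carbon; simple reduction or attack on the ester may compete). The fallback sets out from 11 and uses a SmI2 ketyl–carbonyl (pinacol) cyclisation (THF, t-BuOH, −78 °C → rt), which tolerates the ester, to give the cis-diol tert-butyl 3-[(1R,2R,4aS)-8,8a-dihydroxy-1,2,5,5-tetramethyldecahydronaphthalen-1-yl]propanoate F6. Thiophosgene and DMAP convert it into the 8,8a-cyclic thionocarbonate of that diol F7, and Corey–Winter elimination with P(OMe)3 at 110 °C comes back to the route at 12.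

## Further compounds

F1 | step 1 | (5R)-5-methyl-2-(2-methylhex-5-en-2-yl)cyclohexan-1-one (C2-epimer mixture) | C[C@@H]1CCC(C(C)(C)CCC=C)C(=O)C1
F2 | step 1 | 4-methyl-4-[(4R)-4-methyl-2-oxocyclohexyl]pentanal (epimer mixture at the ring carbon bearing the side chain) | C[C@@H]1CCC(C(C)(C)CCC=O)C(=O)C1
F3 | step 4 | (2R,3R,6S)-6-[4-(1,3-dioxolan-2-yl)-2-methylbutan-2-yl]-2,3-dimethyl-2-(prop-2-en-1-yl)cyclohexan-1-one | C=CC[C@@]1(C)C(=O)[C@H](C(C)(C)CCC2OCCO2)CC[C@H]1C
F4 | step 4 | 4-[(1S,3R,4R)-3,4-dimethyl-2-oxo-3-(prop-2-en-1-yl)cyclohexyl]-4-methylpentanal | C=CC[C@@]1(C)C(=O)[C@H](C(C)(C)CCC=O)CC[C@H]1C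
F5 | step 4 | (1R,2R,4aS)-1,2,5,5-tetramethyl-1-(prop-2-en-1-yl)-1,2,3,4,4a,5,6,7-octahydronaphthalene | C=CC[C@@]1(C)C2=CCCC(C)(C)[C@@H]2CC[C@H]1C
F6 | step 6 | tert-butyl 3-[(1R,2R,4aS)-8,8a-dihydroxy-1,2,5,5-tetramethyldecahydronaphthalen-1-yl]propanoate (cis-8,8a-diol, configuration at C8 and C8a not assigned) | CC(C)(C)OC(=O)CC[C@@]1(C)C2(O)C(O)CCC(C)(C)[C@@H]2CC[C@H]1C
F7 | step 6 | 8,8a-cyclic thionocarbonate of the diol F6 | CC(C)(C)OC(=O)CC[C@@]1(C)C23OC(=S)OC2CCC(C)(C)[C@@H]3CC[C@H]1C
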